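The numbers in the tables are simulated on assumed constants; scatter was added.

At 12.0 h the ochre run, a closed stirred flask, has 1% of its Q left and reads 80% as G, the monomer in chains, yet it was charged with 1.9 mM of the initiator Z against 0.076 M of Q. That is 32.0 G for each Z charged. So I write the balance of Z: what was charged equals free Z plus what Z has become. Spent once per G, Z covers 2.50% of the Q. The rest needs a form of Z that survives each addition; then Q falls first order (pseudo-first-order), with a constant k that should not move with the Q charge. With Z equal and Q charges 3.95 apart, the early Q readings give a mean k of 0.279 /h. Its inverse is the lifetime of Q, τ = 3.58 h.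

all flasks: Z 1.9 mM
- ochre: Q 0.076 M; run made earlier
- green: Q 0.038 M; run made earlier
- teal: Q 0.15 M; run made earlier
- east: Q 0.076 M; everything together in a closed stirred flask, run for 30 h; time 30 h
- north-east: Q 0.076 M; a single well-mixed tank run continuously and read at steady state, 30 h in it on average
- west: Q 0.076 M; a tube with plug flow, the mixed feed as stated, residence time 30 h; time 30 h
- south-west: Q 0.076 M (fed, over 24.0 h); all but Q at the start; Q goes in evenly over 24.0 h, the run ends at 30 h; time 30 h

- ochre (time / h: G / %, Q / %): 2.50: 47, 52; 6.00: 75, 17; 12.0: 80, 1; 30.0: 71, 2
- green (time / h: G / %, Q / %): 6.00: 73, 22; 12.0: 80, 2; 20.0: 74, 0; 25.0: 74, 3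
- teal (time / h: G / %, Q / %): 3.00: 55, 42; 8.00: 81, 5; 15.0: 81, 0; 25.0: 74, 0

(readings scatter by 2 percentage points)

* the set-up with the highest amount of G at the outlet or at the end, in percent of the Q put in ("none" if the first two lie within 2 percentage points) (east / north-east / west / south-west / none)
* amount of G at the outlet or at the end, in percent of the Q put in, east
* amount of G at the outlet or at the end, in percent of the Q put in, north-east
* amount of G at the outlet or at the end, in percent of the Q put in, west
* amount of G at the outlet or at the end, in percent of the Q put in, south-west

- the stated concentrations are those of everything mixed, before any reaction; amounts are the same in each set-up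
- the numbers in the tables scatter with a standard deviation of 2 percentage points
- the feed brings no volume worth counting
- the earlier runs were made in a closed, stirred flask
- a reading or a percentage of G counts all its forms, free or not

Now τ does the work. In the tank I reckon Q left as 1/(1 + t/τ), which is 10.7%. In south-west, Q enters evenly and leaves with lifetime τ, so it stands near τ/tf, 14.9%, when the feed ends and 2.80% at the end of the run. G also ages: ochre sinks from 80% to 71% while Q reads 1% and 2%. East and west share one history, so I take that 71%; for the tank I scale it by the Q reacted, to 63.4%. In south-west the mean age of G is 14.4 h, against 26.4 h in east. That matches a closed flask at 18.0 h, between teal's 81% and green's 74%; their mean less the Q left gives 74.7%, so I choose south-west.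

The forecast, with figures above mine, gives 73.5% for east and west, 70% for north-east and 76% for south-west, and names south-west because “the G made late has less time to relax”.

The flask gives 69.6% in east, 69.6% in west, 65.6% in north-east and 76.9% in south-west, so south-west is best.

    Q + Z → J + G (k = 25.0 /M/h)
    G ⇌ L (K = 0.600, k = 0.0240 /h)
    Q + J → G + J, rate k3*[J]*[Q] (k = 170 /M/h)
    Z + G ⇌ E (K = 69.0 /M, k = 9.60 /M/h)

The surviving form of Z is J: when the feed ends in south-west it holds nearly all of the charge, 0.00179 M of 1.9 mM, and my 14.9% of Q stands against 13.8% in that flask. In north-east, my 10.7% stands against 13.2%. The main reason the G of north-east stays so far below the Q put in is the step from G to L, both ways. With that step struck out, north-east gives 86.2% instead of 65.6%.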